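**Plan**

Retrosynthesis: the ring alkene C3=C4 and an isopropenyl group are put back into the target to give a spiro diene. Both C–C bonds from its spiro carbon between the two ring carbonyls are then cut, first the one to the isopropenyl-bearing CH (cyclopentane), then the one to pinane C2. Last, the enol ether C(sp2)–O bond is cut to give a cis-C4 allylic alcohol and a vinylogous acid chloride.
Enabling feature: pinane C2 and the dione-flanked spiro carbon are both fully substituted and are bonded on the face of the six-membered pinane ring syn to the C6 CMe2 bridge, and that spiro carbon also bonds to the isopropyl-bearing CH of the cyclopentane. A cis oxygen on C4, allylic to C2=C3, can therefore hand the carbon between the two carbonyls of a cyclohexene-1,3-dione to C2 by a [3,3] shift, and that carbon can then be alkylated a second time.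
Forward: the pinane bicycle comes from (+)-β-pinene, and the six-carbon chain is joined to C2 by Grignard addition and oxidative transposition. The cyclohexenedione ring is made separately by dearomatising C-methylation of a phloroglucinol ester. The halves are joined through oxygen and the cyclopentane is closed last.
Stereochemistry: C1 and C5 come from (+)-β-pinene, the C4 carbinol centre from Luche reduction opposite to the CMe2 bridge, and C2 from suprafacial chirality transfer in the Claisen shift. The isopropenyl-bearing carbon and the spiro dione carbon are set in the 5-exo ring closure.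
Locants of the bicycle follow the pinane numbering of β-pinene throughout (C1 and C5 bridgeheads, C2 next to C1, C4 next to C5, C6 the CMe2 bridge, C7 the CH2 bridge).

Key step: step 13

Remark: the vinylogous chloride of the dione is assumed to form at the carbonyl remote from CMe2, so the Claisen precursor carries its enol ether oxygen on that carbon; the enol ether on the other dione carbonyl would rearrange to the same C-allylated dione, so the key step does not depend on this assumption.

**Route**

Step 1
Reactants: 1 (+)-β-pinene ((1R,5R)-6,6-dimethyl-2-methylidenebicyclo[3.1.1]heptane)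
Product: 2 nopinone ((1S,5R)-6,6-dimethylbicyclo[3.1.1]heptan-2-one)
Conditions: O3, CH2Cl2/MeOH, −78 °C; then Me2S, −78 → 23 °C
Reagents that add atoms: ozone, [O-][O+]=O
Why: Ozonolysis with reductive work-up cleaves the only alkene, the exocyclic methylidene group, and does not touch the two bridgehead stereocentres.

Step 2
Reactants: 2 nopinone
Product: 3 apoverbenone ((1S,5S)-6,6-dimethylbicyclo[3.1.1]hept-3-en-2-one)
Conditions: IBX (2-iodoxybenzoic acid), DMSO/PhF, 75 °C
Reagents that add atoms: none
Why: Dehydrogenation with IBX through the enol can only introduce the C3=C4 double bond because the other α-carbon is a bridgehead, so one enone forms and both bridgehead stereocentres are unchanged.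

Step 3
Reactants: 3 apoverbenone; 4 homoprenyl bromide (5-bromo-2-methylpent-2-ene)
Product: 6 tertiary allylic alcohol 6,6-dimethyl-2-(4-methylpent-3-enyl)bicyclo[3.1.1]hept-3-en-2-ol (hydroxyl syn to the C6 bridge), via homoprenylmagnesium bromide 5 (not isolated)
Conditions: 4, Mg, THF, 23 → 40 °C; then 3, THF, −78 → 0 °C; pH 7 buffer
Reagents that add atoms: none
Why: Grignard 1,2-addition to the enone carbonyl from the face opposite to the CMe2 bridge gives the tertiary allylic alcohol, and the configuration of its carbinol carbon is of no consequence because the next step removes it.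

Step 4
Reactants: 6 tertiary allylic alcohol
Product: 7 enone 6,6-dimethyl-2-(4-methylpent-3-enyl)bicyclo[3.1.1]hept-2-en-4-one
Conditions: C5H5NH[CrO3Cl] (pyridinium chlorochromate), CH2Cl2, 23 °C
Reagents that add atoms: pyridinium chlorochromate, [O-][Cr](=O)(=O)Cl.c1cc[nH+]cc1
Why: In the Babler–Dauben oxidative transposition the tertiary allylic chromate ester undergoes a [3,3] shift to the C4 chromate, which is oxidised to the enone, so oxygen moves from C2 to C4 and the chain stays on the β-carbon C2.

Step 5
Reactants: 7 enone
Product: 8 allylic alcohol 2-[(E)-5-hydroxy-4-methylpent-3-enyl]-6,6-dimethylbicyclo[3.1.1]hept-2-en-4-one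
Conditions: SeO2 (cat.), t-BuOOH, CH2Cl2, 23 °C
Reagents that add atoms: tert-butyl hydroperoxide, CC(C)(C)OO
Why: Riley-type allylic oxidation with catalytic SeO2 (ene reaction then [2,3] shift) hydroxylates the (E)-methyl group of the electron-rich trisubstituted alkene, whereas the electron-poor enone alkene does not enter the ene step.

Step 6
Reactants: 8 allylic alcohol
Product: 9 allylic chloride 2-[(E)-5-chloro-4-methylpent-3-enyl]-6,6-dimethylbicyclo[3.1.1]hept-2-en-4-one
Conditions: PPh3, N-chlorosuccinimide, THF, 0 → 23 °C
Reagents that add atoms: N-chlorosuccinimide, O=C1CCC(=O)N1Cl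
Why: Appel-type chlorination through the alkoxyphosphonium salt replaces the primary allylic hydroxyl by direct SN2 displacement, without allylic shift or change of alkene geometry.

Step 7
Reactants: 9 allylic chloride
Product: 10 cis-allylic alcohol 2-[(E)-5-chloro-4-methylpent-3-enyl]-6,6-dimethylbicyclo[3.1.1]hept-2-en-4-ol (hydroxyl syn to the C6 bridge)
Conditions: NaBH4, CeCl3·7H2O, MeOH, −40 °C
Reagents that add atoms: none
Why: Luche 1,2-reduction delivers hydride to the enone carbonyl from the face opposite to the CMe2 bridge, as in the reduction of verbenone to cis-verbenol, so the new C4 stereocentre carries its oxygen syn to C6 and the allylic chloride is not touched.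

Step 8
Reactants: 11 methyl 2,4,6-trihydroxybenzoate
Product: 12 methyl 2,6-dihydroxy-4-methoxybenzoate
Conditions: Me2SO4 (1.0 equiv), K2CO3 (1.0 equiv), acetone, 23 °C
Reagents that add atoms: dimethyl sulfate, COS(=O)(=O)OC
Why: Williamson O-methylation should occur at the 4-hydroxyl because it is the most acidic phenol and the only one not engaged in a hydrogen bond to the ester group.

Step 9
Reactants: 12 methyl 2,6-dihydroxy-4-methoxybenzoate
Product: 13 methyl 2-hydroxy-4-methoxy-3,5,5-trimethyl-6-oxocyclohexa-1,3-diene-1-carboxylate
Conditions: NaOMe (4 equiv), MeI (3.3 equiv), MeOH, 0 → 65 °C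
Reagents that add atoms: iodomethane, CI
Why: Base-mediated C-methylation of the phloroglucinol-type nucleus (alkylative dearomatisation as practised on acylphloroglucinols) methylates both free ring carbons and then one of them again, which is the same carbon by symmetry, and stops there because the β-tricarbonyl anion that results has only its weakly nucleophilic ester-bearing carbon left.

Step 10
Reactants: 13 trimethylated ester
Product: 15 5-methoxy-4,6,6-trimethylcyclohex-4-ene-1,3-dione, via carboxylic acid 14 (not isolated)
Conditions: KOH, MeOH/H2O, 65 °C; then AcOH to pH 5, 23 → 40 °C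
Reagents that add atoms: none
Why: Saponification and decarboxylation of the resulting β-keto acid remove the blocking ester, while the hindered methyl enol ether should survive because conjugate exchange at its carbon in methanolic base only returns a methoxy group and the acidification is kept at pH 5.

Step 11
Reactants: 15 5-methoxy-4,6,6-trimethylcyclohex-4-ene-1,3-dione
Product: 16 3-chloro-5-methoxy-4,6,6-trimethylcyclohexa-2,4-dien-1-one
Conditions: (COCl)2, DMF (cat.), CH2Cl2, 0 → 23 °C
Reagents that add atoms: oxalyl chloride, O=C(Cl)C(Cl)=O
Why: Vinylogous acid chloride formation (Vilsmeier-type activation of the enolised 1,3-dione, then addition–elimination of chloride) is expected at C3, the less hindered and more electron-rich carbonyl remote from the CMe2 carbon.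

Step 12
Reactants: 10 cis-allylic alcohol; 16 vinylogous chloride
Product: 17 enol ether 3-({2-[(E)-5-chloro-4-methylpent-3-enyl]-6,6-dimethylbicyclo[3.1.1]hept-2-en-4-yl}oxy)-5-methoxy-4,6,6-trimethylcyclohexa-2,4-dien-1-one (C4–O syn to the C6 bridge)
Conditions: KN(SiMe3)2, THF, −78 °C; then 16, −78 → 0 °C
Reagents that add atoms: none
Why: Addition–elimination of the potassium alkoxide at the β-carbon of the vinylogous acid chloride forms the O–C(sp2) bond, so the C4–O bond and its cis configuration are not touched, and at low temperature this acyl-type substitution should outrun SN2 attack of the alkoxide on the allylic chloride.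

Step 13
Reactants: 17 enol ether
Product: 19 spiro diene (cyclopentane spiro-fused to pin-3-ene at C2 and to the 5-methoxy-4,6,6-trimethylcyclohex-4-ene-1,3-dione ring at its C2; isopropenyl on the CH next to the dione carbon), via Claisen product 18 (not isolated)
Conditions: PhMe, 150 °C, base-washed sealed tube; then Cs2CO3, DMF, 23 → 50 °C
Reagents that add atoms: none
Why: On heating, the allyl vinyl ether unit C2=C3–C4–O–C=CH of 17 undergoes a concerted [3,3] sigmatropic shift, the Claisen rearrangement known for 3-allyloxy-enones, which breaks the C4–O bond, forms the bond from the dione CH carbon to pinane C2 and gives the 2-substituted 1,3-dione 18. Because the shift is suprafacial on the rigid pinene ring, the dione carbon arrives on the face of C2 that carried the C4 oxygen, syn to the C6 bridge, so the C2 stereocentre is set by chirality transfer from C4 and needs only the cis configuration of 17. Cs2CO3 then deprotonates 18 between its carbonyls and the anion attacks the CH= carbon of the (E)-allylic chloride with allylic shift and loss of chloride, the intramolecular SN2′ C-alkylation of β-dicarbonyl anions that is known to give vinylcyclopentanes; the cyclopentane closes in the 5-exo-trig mode and the isopropenyl group is left behind. The isopropenyl-bearing stereocentre is controlled by the fold of the tether, which should place the forming isopropenyl group on the cyclopentane face of the sp2 carbon C3 and not of the bridgehead C1, and the spiro dione carbon is controlled by the rotamer of the planar dione anion about the new C2–C bond, which should turn the carbonyl flanked by CMe2 away from the incoming allyl unit; this second bias is small and is the weakest point of the step. The step needs C- over O-alkylation and SN2′ over SN2 attack, and ring size secures both, since O-attack at the same carbon would give a seven-membered cyclic enol ether and C-attack at CH2Cl would force the (E)-alkene into a seven-membered ring. Nonpolar solvent and a base-washed vessel are chosen to suppress ionisation of the allylic enol ether during the thermal stage.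

Step 14
Reactants: 19 spiro diene
Product: 20 target CNP0307059.1
Conditions: H2 (1 atm), Pd/C, EtOAc, 23 °C
Reagents that add atoms: none
Why: Heterogeneous catalytic hydrogenation saturates the 1,1-disubstituted isopropenyl alkene and the cis-disubstituted ring alkene, creates no new stereocentre, and should leave the tetrasubstituted vinylogous-ester alkene and the ketones untouched.

**Compound list**

1 | (+)-β-pinene, (1R,5R)-6,6-dimethyl-2-methylidenebicyclo[3.1.1]heptane | C=C1CC[C@@H]2C[C@H]1C2(C)C | starting material
2 | nopinone, (1S,5R)-6,6-dimethylbicyclo[3.1.1]heptan-2-one | O=C1CC[C@@H]2C[C@H]1C2(C)C | intermediate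
3 | apoverbenone, (1S,5S)-6,6-dimethylbicyclo[3.1.1]hept-3-en-2-one | O=C1C=C[C@@H]2C[C@H]1C2(C)C | intermediate
4 | homoprenyl bromide, 5-bromo-2-methylpent-2-ene | CC(C)=CCCBr | starting material
5 | homoprenylmagnesium bromide, (4-methylpent-3-enyl)magnesium bromide | CC(C)=CCC[Mg]Br | intermediate
6 | 6,6-dimethyl-2-(4-methylpent-3-enyl)bicyclo[3.1.1]hept-3-en-2-ol, hydroxyl syn to the C6 bridge, bridgeheads as in 1 | O[C@@]1(CCC=C(C)C)C=C[C@@H]2C[C@H]1C2(C)C | intermediate
7 | 6,6-dimethyl-2-(4-methylpent-3-enyl)bicyclo[3.1.1]hept-2-en-4-one (pinane numbering), bridgeheads as in 1 | CC(C)=CCCC1=CC(=O)[C@@H]2C[C@H]1C2(C)C | intermediate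
8 | 2-[(E)-5-hydroxy-4-methylpent-3-enyl]-6,6-dimethylbicyclo[3.1.1]hept-2-en-4-one, bridgeheads as in 1 | OC/C(C)=C/CCC1=CC(=O)[C@@H]2C[C@H]1C2(C)C | intermediate
9 | 2-[(E)-5-chloro-4-methylpent-3-enyl]-6,6-dimethylbicyclo[3.1.1]hept-2-en-4-one, bridgeheads as in 1 | ClC/C(C)=C/CCC1=CC(=O)[C@@H]2C[C@H]1C2(C)C | intermediate
10 | 2-[(E)-5-chloro-4-methylpent-3-enyl]-6,6-dimethylbicyclo[3.1.1]hept-2-en-4-ol, C4 hydroxyl cis (syn) to the C6 CMe2 bridge, bridgeheads as in 1 | ClC/C(C)=C/CCC1=C[C@@H](O)[C@@H]2C[C@H]1C2(C)C | intermediate
11 | methyl 2,4,6-trihydroxybenzoate | COC(=O)c1c(O)cc(O)cc1O | starting material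
12 | methyl 2,6-dihydroxy-4-methoxybenzoate | COC(=O)c1c(O)cc(OC)cc1O | intermediate
13 | methyl 2-hydroxy-4-methoxy-3,5,5-trimethyl-6-oxocyclohexa-1,3-diene-1-carboxylate | COC(=O)C1=C(O)C(C)=C(OC)C(C)(C)C1=O | intermediate
14 | 2-hydroxy-4-methoxy-3,5,5-trimethyl-6-oxocyclohexa-1,3-diene-1-carboxylic acid | OC(=O)C1=C(O)C(C)=C(OC)C(C)(C)C1=O | intermediate
15 | 5-methoxy-4,6,6-trimethylcyclohex-4-ene-1,3-dione | COC1=C(C)C(=O)CC(=O)C1(C)C | intermediate
16 | 3-chloro-5-methoxy-4,6,6-trimethylcyclohexa-2,4-dien-1-one | ClC1=CC(=O)C(C)(C)C(OC)=C1C | intermediate
17 | enol ether of 10 on the C3 oxygen of 15: 3-({2-[(E)-5-chloro-4-methylpent-3-enyl]-6,6-dimethylbicyclo[3.1.1]hept-2-en-4-yl}oxy)-5-methoxy-4,6,6-trimethylcyclohexa-2,4-dien-1-one, C4–O syn to the C6 bridge | ClC/C(C)=C/CCC1=C[C@@H](OC2=CC(=O)C(C)(C)C(OC)=C2C)[C@@H]3C[C@H]1C3(C)C | intermediate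
18 | 2-{2-[(E)-5-chloro-4-methylpent-3-enyl]-6,6-dimethylbicyclo[3.1.1]hept-3-en-2-yl}-5-methoxy-4,6,6-trimethylcyclohex-4-ene-1,3-dione, dione ring on the face of C2 syn to the C6 bridge, drawn as an enol | COC1=C(C)C(=O)C(=C(O)C1(C)C)[C@@]2(CC/C=C(C)/CCl)C=C[C@@H]3C[C@H]2C3(C)C | intermediate
19 | spiro diene: cyclopentane spiro-fused at pin-3-ene C2 and at C2 of the 5-methoxy-4,6,6-trimethylcyclohex-4-ene-1,3-dione ring; dione carbon on C2 syn to the C6 bridge; isopropenyl on the adjacent CH, cis to C3 and to the enone carbonyl, trans to C1 and to the CMe2-flanked carbonyl | COC1=C(C)C(=O)[C@@]2(C(=O)C1(C)C)[C@@H](C(C)=C)CC[C@@]23C=C[C@@H]4C[C@H]3C4(C)C | intermediate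
20 | CNP0307059.1: tetrahydro derivative of 19 with an isopropyl group and a saturated pinane ring, same configuration at all five stereocentres | COC1=C(C)C(=O)[C@@]2(C(=O)C1(C)C)[C@@H](C(C)C)CC[C@@]21CC[C@@H]2C[C@H]1C2(C)C | target

**Step count and risks**

Total step count: 14. Longest linear sequence: 10 steps (steps 1 to 7, then 12, 13 and 14).

Step 13. The [3,3] shift has to bring the dienone ring under the syn methyl group of the C6 bridge, so it may be slower than ionisation of the allylic enol ether, with loss of the dione and elimination to a diene; traces of HCl shed by the allylic chloride at 150 °C would catalyse this. In the second stage the hindered dione anion may alkylate slowly, at oxygen, or through the other rotamer about the C2–C bond, which would invert the spiro dione carbon. The fallback replaces the chloride by a thermally inert carbonate and closes the ring by Tsuji–Trost allylic alkylation under neutral conditions. It sets out from 8: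
- Boc2O and DMAP in CH2Cl2 should give the carbonate enone F1.
- Luche reduction (NaBH4, CeCl3·7H2O, MeOH) should give the cis-allylic alcohol carbonate F2.
- Its potassium alkoxide (KN(SiMe3)2) and 16, as in step 12, should give the enol ether carbonate F3.
- Heating in toluene at 150 °C should give the Claisen product carbonate F4, which can be purified at this stage.
- Pd2(dba)3 with PPh3, or with either enantiomer of a chiral bisphosphine so that the catalyst and not the substrate selects the face and rotamer, in THF at 23 °C should ionise the carbonate to a π-allyl complex of divalent palladium. The tert-butoxide released deprotonates the dione and the cyclopentane closes by 5-exo attack.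

The fallback comes back to the route at 19.

Step 12. The secondary alkoxide of 10 and the β-carbon of 16 are both hindered, so SN2 attack of the alkoxide on the allylic chloride of a second molecule, giving oligomeric ethers, may compete with the addition–elimination. The fallback keeps the primary oxygen silylated through the coupling and installs chloride last. It sets out from 8:
- t-BuPh2SiCl and imidazole in DMF should give the silyl ether enone F5.
- Luche reduction should give the cis-allylic alcohol silyl ether F6.
- KN(SiMe3)2 and 16 should give the silylated enol ether F7.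
- Bu4NF in THF should free the primary allylic alcohol F8.
- PPh3 and N-chlorosuccinimide at 0 °C should convert it into the chloride.

The fallback comes back to the route at 17.

Step 9. After two C-methylations the arene carries only two phenoxide oxygens and an ester, so the third, dearomatising methylation may stall at the dimethylated arene or be diverted to oxygen. The fallback dearomatises first and methylates oxygen afterwards. It sets out from 11:
- NaOMe and MeI (3 equiv) in MeOH should C-methylate the free phloroglucinol ester to methyl 2,4-dihydroxy-3,5,5-trimethyl-6-oxocyclohexa-1,3-diene-1-carboxylate F9, which is separated from its di- and tetramethyl congeners.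
- Me3SiCHN2 in MeOH/PhMe should then methylate the only enol oxygen not hydrogen-bonded to the ester, the one between the C-methyl and CMe2 carbons.

The fallback comes back to the route at 13.

Further compounds
F1 | step 13 | tert-butyl carbonate of 8, tert-butyl (E)-5-(6,6-dimethyl-4-oxobicyclo[3.1.1]hept-2-en-2-yl)-2-methylpent-2-enyl carbonate | CC(C)(C)OC(=O)OC/C(C)=C/CCC1=CC(=O)[C@@H]2C[C@H]1C2(C)C
F2 | step 13 | cis-allylic alcohol carbonate, C4 hydroxyl syn to the C6 bridge | CC(C)(C)OC(=O)OC/C(C)=C/CCC1=C[C@@H](O)[C@@H]2C[C@H]1C2(C)C
F3 | step 13 | enol ether carbonate, analogue of 17 with OCO2t-Bu in place of Cl | CC(C)(C)OC(=O)OC/C(C)=C/CCC1=C[C@@H](OC2=CC(=O)C(C)(C)C(OC)=C2C)[C@@H]3C[C@H]1C3(C)C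
F4 | step 13 | Claisen product carbonate, analogue of 18 with OCO2t-Bu in place of Cl, drawn as an enol | COC1=C(C)C(=O)C(=C(O)C1(C)C)[C@@]2(CC/C=C(C)/COC(=O)OC(C)(C)C)C=C[C@@H]3C[C@H]2C3(C)C
F5 | step 12 | tert-butyldiphenylsilyl ether of 8 | CC(C)(C)[Si](OC/C(C)=C/CCC1=CC(=O)[C@@H]2C[C@H]1C2(C)C)(c3ccccc3)c4ccccc4
F6 | step 12 | cis-allylic alcohol silyl ether, C4 hydroxyl syn to the C6 bridge | CC(C)(C)[Si](OC/C(C)=C/CCC1=C[C@@H](O)[C@@H]2C[C@H]1C2(C)C)(c3ccccc3)c4ccccc4
F7 | step 12 | silylated enol ether, analogue of 17 with OSiPh2t-Bu in place of Cl | CC(C)(C)[Si](OC/C(C)=C/CCC1=C[C@@H](OC2=CC(=O)C(C)(C)C(OC)=C2C)[C@@H]3C[C@H]1C3(C)C)(c4ccccc4)c5ccccc5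
F8 | step 12 | primary allylic alcohol, analogue of 17 with OH in place of Cl | OC/C(C)=C/CCC1=C[C@@H](OC2=CC(=O)C(C)(C)C(OC)=C2C)[C@@H]3C[C@H]1C3(C)C
F9 | step 9 | methyl 2,4-dihydroxy-3,5,5-trimethyl-6-oxocyclohexa-1,3-diene-1-carboxylate | COC(=O)C1=C(O)C(C)=C(O)C(C)(C)C1=O
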